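The vessel is closed and stirred, and I charge it with free monomer, initiator and transfer agent.

all flasks: free monomer 0.050 M

|  | transfer agent | initiator | remark | time |
|---|---|---|---|---|
| theta | 2.5 mM | 1.5 mM | run made earlier |  |
| epsilon | 10 mM | 1.5 mM | run made earlier |  |
| gamma | 5 mM | 3 mM | run made earlier |  |
| flask | 5.00 mM | 1.5 mM |  | 4.0 d |

| run | time / d | monomer in chains / % | free monomer / % |
|---|---|---|---|
| theta | 0.625 | 22.4 | 56.9 |
| theta | 1.25 | 34.8 | 33.0 |
| theta | 1.67 | 40.3 | 24.2 |
| theta | 2.50 | 45.5 | 12.0 |
| theta | 3.00 | 47.4 | 8.0 |
| theta | 4.00 | 48.3 | 3.8 |
| epsilon | 0.208 | 11.2 | 81.9 |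
| epsilon | 0.625 | 22.6 | 57.4 |
| epsilon | 1.04 | 30.0 | 41.2 |
| epsilon | 1.67 | 37.0 | 26.3 |
| epsilon | 2.50 | 42.5 | 13.7 |
| epsilon | 3.00 | 42.4 | 10.9 |
| epsilon | 4.00 | 44.8 | 5.0 |
| gamma | 0.833 | 46.9 | 32.3 |
| gamma | 1.67 | 59.8 | 12.6 |
| gamma | 2.50 | 65.6 | 4.8 |
| gamma | 3.00 | 65.6 | 1.8 |
| gamma | 4.00 | 66.3 | 1.1 |

(readings scatter by 0.5 percentage points)

- the average divides the monomer in chains by the number of chains begun, living and dead together
- the numbers in the tables scatter by 0.5 percentage points (one standard deviation)
- on the list of suspects stand: living end + transfer agent -> dead chain; free monomer -> uncatalysed product; free monomer + living end -> monomer in chains + living end; monomer in chains -> over-reaction product; free monomer + initiator -> living end + monomer in chains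
- the earlier runs do not show the number of chains; that part of a forecast is a guess

* whether the average number of monomer units in a chain (chains begun, living or dead) reaches 5.0 by 4.0 d (no / yes)
* average number of monomer units in a chain (chains begun, living or dead) at 4.0 d

First I let the main step run by itself: each initiator starts one chain, living ends add free monomer, and once every initiator has begun its chain the length climbs towards the charge ratio, a ceiling of 33.3 units. The earlier runs do not show the number of chains, so this count is my assumption. Then I add the uncatalysed step. It and growth are two drains on one tank, each proportional to the free monomer, so when I divide one rate by the other, free monomer and time drop out. While the living ends hold, a constant selectivity factor remains. At 4.00 d the theta run has 50.2% of its reacted free monomer in chains.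

Next I add the transfer agent, which stops living ends. The epsilon run, with more of it, reads 47.2%. The flask lies a third of the way from theta to epsilon, so I take its chain share, monomer in chains per free monomer reacted, as 49.2%. The gamma run, with the flask's transfer agent and twice its initiator, reads 67.0%, which puts its ratio of chain share to remainder at 2.10 times the figure I take for the flask. The chain columns show no clear fall, so I add nothing for over-reaction.

The same interpolation leaves 4.20% free monomer, so ceiling times share times reacted part gives me 15.7 at 4.0 d. With that count of chains, a length of 5.0 needs 15.0% of the charge in chains, and theta and epsilon, on either side of the flask in transfer agent, read more than that, 22.4% and 22.6%, at 0.625 d, so I answer yes.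

The forecast says yes and 15.8, on the ground that “Killing creates no new chains”. The flask answers yes, with a length of 15.7, on these steps:

    living end + transfer agent → dead chain (kL = 0.0156 M⁻¹ min⁻¹)
    free monomer → uncatalysed product (k = 2.95 × 10⁻⁴ min⁻¹)
    free monomer + living end → monomer in chains + living end, rate k3*[living end]*[free monomer] (k = 0.208 M⁻¹ min⁻¹)
    monomer in chains → over-reaction product (k = 3.00 × 10⁻⁶ min⁻¹)
    free monomer + initiator → living end + monomer in chains (k = 1.07 M⁻¹ min⁻¹)

The length passes 5.0 at 0.337 d, with 27.1% of the free monomer reacted. At 4.00 d the free monomer left is 4.1%, and ceiling, chain share and reacted part then multiply to 15.7. At 40.0 d, with free monomer at 0%, the chain share leaves 50.8% for uncatalysed product, and that product stands at 50.6%.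

The runs were generated by integration from invented constants, and the scatter is random.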